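## The problem

Diplotrin A (12) is an achiral flavone. A benzopyranone (rings A and C) carries ring B on C2 through the C2–C1′ bond, and oxygen sits on C3, C7, C8, C2′, C4′ and C5′. The carbon skeleton is small, so the real task is to place six oxygens and to leave exactly two of them, O2′ and O5′, unmethylated. The target has no stereocentre, so any stereocentre made on the way is transient and needs no absolute control. The 2′,5′-hydroquinone is electron-rich and air-sensitive and tolerates neither organometallic reagents nor oxidants, so it should be unveiled last. The methyl ethers and the vinylogous ester of ring C argue against hot protic or Lewis acids. The two free phenols are para to each other and flank the 4′-methoxy group, which makes ring B the reduced form of a methoxy-p-quinone. That quinone can be reached from a 2,4,5-trimethoxyphenyl ring by oxidative demethylation, so all ring B oxygens can travel as methyl ethers. Finally, C2 and C3 of ring C are the β- and α-carbons of an enone and bear an aryl group and an oxygen. This is the imprint of conjugate arylation at C2 followed by oxidation of the C3 enolate, on a chromone whose ring C is already closed.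

## Retrosynthesis

**12 to 10 (O2′–CH3 and O5′–CH3).** Hydroquinone 12 is the reduction product of quinone 11, and 11 is what (NH4)2Ce(NO3)6 should make from the hexamethyl ether 10. Only the 2′/5′ pair is a para-dimethoxy pair on an electron-rich ring, so this cut singles out two of six methyl ethers without protecting groups. The neighbouring option, benzyl or acetal groups on O2′ and O5′, would need a non-commercial ring B bromide. Precursor 10 is robust and has all oxygens capped. The forward reaction must oxidise ring B and spare ring A, which the C4 carbonyl deactivates.

**10 to 9 (O3–CH3).** The 3-methoxy group is installed on flavonol 9, whose only acidic site is the 3-OH. Methylation is placed here and not earlier because the corresponding hydroxyl of 8 is a base-sensitive α-ketol, and not later because a free flavonol would not survive tetravalent cerium.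

**9 to 8 (C2=C3 unsaturation).** Flavonol 9 is the dehydrogenation product of the dihydroflavonol 8. This cut adds two stereocentres in the retrosynthetic direction, but both are made in one step and then erased, so they cost nothing. It turns the C2/C3 pattern into that of a saturated β-aryl-α-hydroxy ketone.

**8 to 4 and 6 (C2–C1′ and C3–O; key disconnection).** Cutting both bonds at the C2=C3 bond of a chromone gives 7,8-dimethoxychromone 4 and the ring B Grignard reagent 6. The enolate 7 lies between them. The neighbouring cuts are closure of ring C at C4–C4a or O1–C2, or construction of ring B; each needs a more elaborate acyclic or alkynyl precursor. Here ring C is already present, both partners are one step from purchasable compounds, and the 3-oxygen arrives in the same operation. The forward step needs 1,4- rather than 1,2-addition and hydroxylation of the enolate before it can ring-open.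

**4 to 1 and 2; 6 to 5.** Chromone 4 is cut at C2–C3 and O1–C2. The acetyl methyl of acetophenone 1 supplies C3, the acetal carbon of 2 supplies C2, and the enaminone 3 cyclises under acid. Reagent 6 comes from bromide 5 by magnesium insertion.

## Roads not taken

**Alternative 1: acylative closure of ring C at C4–C4a.**
- Cut and key step: the aryloxyacrylic acid A2 is activated by P2O5 in CH3SO3H and acylates ring A ortho to the ether oxygen, giving the hexamethyl ether A1.
- Merits: A1 is identical with 10, so this road needs no dehydrogenation and no O3-methylation. After ring formation it is two steps shorter than the chosen plan. The ring A position attacked is para to a methoxy group, so regiochemistry on ring A is sound.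
- Weak points: A2 is a tetrasubstituted alkene that must carry the carboxyl cis to the aryloxy group, and it has to be built in several steps. Under strong acid the double bond can isomerise, and acylation of the more electron-rich ring B then competes. Six methyl ethers in hot sulfonic acid invite demethylation and sulfonation.
- Comparison: the chosen plan gives up the shorter end-game in exchange for purchasable partners, no alkene geometry to control and no strong acid.

**Alternative 2: ring B by furan cycloaddition and aromatisation.**
- Cut and key step: the C1′–C2′ and C5′–C6′ bonds are cut. The silyloxyfuran A5 adds across the alkyne of 2-ethynyl-3,7,8-trimethoxychromone A4, and the oxygen-bridged adduct opens to the phenol A3.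
- Merits: the 1- and 3-oxygens of the diene reinforce each other, so the regiochemistry is matched. A3 already has O2′ and O5′ differentiated from O4′. Only a desilylation remains and no redox end-game is needed; in this respect it is better than the chosen plan.
- Weak points: A4 needs a 3-methoxychromone with a two-carbon handle at C2 and an alkynylation, which is several steps. The alkyne is only moderately activated. With a silyloxyfuran, stepwise Michael-type attack without ring closure and cycloreversion are realistic competitors.
- Comparison: the chosen plan offers short access to both partners and reaction types established on chromones, at the price of two redox steps at the end.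

**Alternative 3: ring expansion of an aurone dibromide.**
- Cut and key step: the O1–C2 and C3–O bonds are cut. Bromine adds to the aurone A8 to give the dibromide A7. Aqueous KOH opens A7 at the bromo-ketal carbon and the phenoxide displaces the benzylic bromide to give the flavonol A6.
- Merits: A6 is identical with 9. The chemistry is ionic, non-cryogenic and free of stereochemical questions, and in operational robustness it is at least equal to the chosen plan.
- Weak points: bromine meets a 2,4,5-trimethoxyphenyl ring, so ring bromination competes with addition to the alkene. The 2′- and 4′-methoxy groups make the benzylic C–Br bond ionisable, so solvolysis and loss of bromine back to A8 compete with ring expansion. The ring A benzofuranone needed for A8 is not purchasable, so the count to A6 is no shorter.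
- Comparison: the chosen plan joins ring B as a nucleophile and keeps electrophilic halogen away from it until the catalytic iodine of step 4.

Key step: step 3

Assumption: 1, 2 and 5 are taken as purchasable, and since both stereocentres made in step 3 are destroyed in step 4, the route is run in the racemic series.

## Route

Step 1
Reactants: 1 2'-hydroxy-3',4'-dimethoxyacetophenone; 2 N,N-dimethylformamide dimethyl acetal
Product: 4 7,8-dimethoxy-4H-chromen-4-one, via enaminone 3 (not isolated)
Conditions: 2 (1.5 equiv), toluene, 110 °C; evaporate; conc. HCl, CH2Cl2, 40 °C
Reagents that add atoms: none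
Why: Condensation of the acetyl methyl group with the formamide acetal gives the enaminone with loss of two methanol; acid then drives intramolecular oxa-Michael addition of the phenol and elimination of dimethylamine, the standard enaminone route to 3-unsubstituted chromones.

Step 2
Reactants: 5 1-bromo-2,4,5-trimethoxybenzene
Product: 6 (2,4,5-trimethoxyphenyl)magnesium bromide (THF solution, titrated and used directly)
Conditions: Mg turnings, BrCH2CH2Br (cat.), THF, 50 °C
Reagents that add atoms: magnesium, [Mg]
Why: Grignard formation by insertion of magnesium into the aryl C–Br bond; the methyl ethers are inert and the ortho-methoxy group stabilises the reagent by chelation.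

Step 3
Reactants: 4 7,8-dimethoxy-4H-chromen-4-one; 6 (2,4,5-trimethoxyphenyl)magnesium bromide
Product: 8 rac-(2R,3R)-3-hydroxy-7,8-dimethoxy-2-(2,4,5-trimethoxyphenyl)chroman-4-one (2,3-trans), via magnesium enolate 7 (not isolated)
Conditions: CuBr·SMe2 (15 mol %), THF, slow addition of 6 (1.3 equiv), −78 → −40 °C; then trans-2-(phenylsulfonyl)-3-phenyloxaziridine (1.8 equiv), THF, −78 °C; aq. NH4Cl
Reagents that add atoms: trans-2-(phenylsulfonyl)-3-phenyloxaziridine, O=S(=O)(c1ccccc1)N1OC1c1ccccc1
Why: This is a tandem copper-catalysed conjugate addition of a Grignard reagent and enolate hydroxylation with an N-sulfonyloxaziridine (Davis oxidation), the closest known types being copper-mediated aryl additions to chromones and oxaziridine hydroxylation of ketone enolates. Transmetalation of 6 to monovalent copper gives an arylcuprate that complexes the C2=C3 bond of 4, adds at C2 and forms the C2–C1′ bond by reductive elimination, leaving the bromomagnesium enolate 7 and returning the copper. No ring is closed; ring C is already present and only its C2=C3 bond is functionalised. The required 1,4- over 1,2-selectivity comes from the soft cuprate and from the vinylogous-ester carbonyl of 4, which the 7-methoxy group para to it deactivates further towards direct Grignard attack. Enolate 7 can only be the C3–C4 enolate because C4a is aromatic, so hydroxylation is regiospecific: C3 attacks the oxaziridine oxygen in an SN2-type step and the adduct collapses to the C3 alkoxide and the sulfonyl imine. C2 is set first without control (racemate); C3 is then set by C2, since the oxidant should approach the enolate face anti to the aryl group and give the 2,3-trans isomer. Catalytic copper and the absence of Me3SiCl leave a reactive magnesium enolate and little sulfide to compete for the oxidant, and −78 °C should suppress β-elimination of the ring oxygen. Any cis isomer or over-oxidised material converges on 9 in step 4, where both stereocentres are erased.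

Step 4
Reactants: 8 rac-(2R,3R)-3-hydroxy-7,8-dimethoxy-2-(2,4,5-trimethoxyphenyl)chroman-4-one
Product: 9 3-hydroxy-7,8-dimethoxy-2-(2,4,5-trimethoxyphenyl)-4H-chromen-4-one
Conditions: I2 (10 mol %), DMSO, 110 °C
Reagents that add atoms: none
Why: Iodine-catalysed dehydrogenation in DMSO, the standard flavanone-to-flavone oxidation applied to a dihydroflavonol: iodination of the C3 enol and loss of HI lead to the aromatic 3-hydroxypyranone, and DMSO re-oxidises HI to iodine. Aromatisation of ring C is the driving force and removes both stereocentres.

Step 5
Reactants: 9 3-hydroxy-7,8-dimethoxy-2-(2,4,5-trimethoxyphenyl)-4H-chromen-4-one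
Product: 10 3,7,8-trimethoxy-2-(2,4,5-trimethoxyphenyl)-4H-chromen-4-one
Conditions: MeI, K2CO3, DMF, rt
Reagents that add atoms: iodomethane, CI
Why: Williamson O-methylation of the flavonol hydroxyl, the only acidic site in 9; carbonate is basic enough to break its hydrogen bond to the C4 carbonyl.

Step 6
Reactants: 10 3,7,8-trimethoxy-2-(2,4,5-trimethoxyphenyl)-4H-chromen-4-one
Product: 11 2-methoxy-5-(3,7,8-trimethoxy-4-oxo-4H-chromen-2-yl)cyclohexa-2,5-diene-1,4-dione
Conditions: (NH4)2Ce(NO3)6 (2.5 equiv), MeCN–H2O, 0 °C
Reagents that add atoms: water, O
Why: Oxidative demethylation of a para-dimethoxyarene by tetravalent cerium: ring B is the most electron-rich arene, its radical cation is attacked by water at C2′ and C5′, and two methanol are lost to give the p-quinone with the 4′-methoxy group retained. Ring A is deactivated by the C4 carbonyl and has only an ortho pair of methoxy groups.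

Step 7
Reactants: 11 2-methoxy-5-(3,7,8-trimethoxy-4-oxo-4H-chromen-2-yl)cyclohexa-2,5-diene-1,4-dione
Product: 12 diplotrin A, 2-(2,5-dihydroxy-4-methoxyphenyl)-3,7,8-trimethoxy-4H-chromen-4-one
Conditions: Na2S2O4, EtOAc–H2O, rt, under N2
Reagents that add atoms: none
Why: Two-electron reduction of the quinone to the hydroquinone by dithionite; the chromone and the methyl ethers are untouched, and work-up under inert gas avoids re-oxidation.

## Compound list

1 | 2'-hydroxy-3',4'-dimethoxyacetophenone | CC(=O)c1ccc(OC)c(OC)c1O | starting material
2 | N,N-dimethylformamide dimethyl acetal | COC(OC)N(C)C | starting material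
3 | (E)-3-(dimethylamino)-1-(2-hydroxy-3,4-dimethoxyphenyl)prop-2-en-1-one | CN(C)/C=C/C(=O)c1ccc(OC)c(OC)c1O | intermediate (not isolated)
4 | 7,8-dimethoxy-4H-chromen-4-one | COc1ccc2c(=O)ccoc2c1OC | intermediate
5 | 1-bromo-2,4,5-trimethoxybenzene | COc1cc(OC)c(Br)cc1OC | starting material
6 | (2,4,5-trimethoxyphenyl)magnesium bromide | COc1cc(OC)c([Mg]Br)cc1OC | intermediate
7 | bromomagnesium 7,8-dimethoxy-2-(2,4,5-trimethoxyphenyl)-2H-chromen-4-olate (racemic; one enantiomer drawn) | COc1ccc2c(c1OC)O[C@H](c1cc(OC)c(OC)cc1OC)C=C2O[Mg]Br | intermediate (not isolated)
8 | rac-(2R,3R)-3-hydroxy-7,8-dimethoxy-2-(2,4,5-trimethoxyphenyl)chroman-4-one (trans; one enantiomer drawn) | O=C1c2ccc(OC)c(OC)c2O[C@H](c2cc(OC)c(OC)cc2OC)[C@H]1O | intermediate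
9 | 3-hydroxy-7,8-dimethoxy-2-(2,4,5-trimethoxyphenyl)-4H-chromen-4-one | COc1cc(OC)c(-c2oc3c(OC)c(OC)ccc3c(=O)c2O)cc1OC | intermediate
10 | 3,7,8-trimethoxy-2-(2,4,5-trimethoxyphenyl)-4H-chromen-4-one | COc1cc(OC)c(-c2oc3c(OC)c(OC)ccc3c(=O)c2OC)cc1OC | intermediate
11 | 2-methoxy-5-(3,7,8-trimethoxy-4-oxo-4H-chromen-2-yl)cyclohexa-2,5-diene-1,4-dione | COC1=CC(=O)C(=CC1=O)c1oc2c(OC)c(OC)ccc2c(=O)c1OC | intermediate
12 | diplotrin A, 2-(2,5-dihydroxy-4-methoxyphenyl)-3,7,8-trimethoxy-4H-chromen-4-one | COc1cc(O)c(-c2oc3c(OC)c(OC)ccc3c(=O)c2OC)cc1O | target

## Step count and risks

Total: 7 steps. Longest linear sequence: 6 steps (steps 1, 3, 4, 5, 6, 7 from 1; equally steps 2 to 7 from 5).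

**Step 3 (key step).** Four things may go wrong:
- sluggish conjugate addition to the deactivated chromone, with direct carbonyl attack by the Grignard reagent taking over;
- ring opening of the enolate by β-elimination of the ring oxygen on warming;
- addition of the enolate to the sulfonyl imine released by the oxidant;
- consumption of the oxidant by surplus aryl-metal species.

Fallback, setting out from 4 and 6: the same copper-catalysed addition is run with Me3SiCl present, which accelerates the 1,4-addition and traps the enolate as the isolable silyl enol ether, rac-[7,8-dimethoxy-2-(2,4,5-trimethoxyphenyl)-2H-chromen-4-yl]oxy(trimethyl)silane F1. F1 is then epoxidised anti to the aryl group with mCPBA (NaHCO3, CH2Cl2, 0 °C; Rubottom oxidation), and acidic work-up removes the silyl group. This returns to the route at 8 and separates C–C from C–O bond formation.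

**Step 6.** Oxidation may be unselective: competing formation of the ortho-quinone across C4′/C5′, attack on ring A or on the enol ether of ring C, nitration, or hydrolysis of the quinone methoxy group on prolonged contact with acid. Fallback, setting out from 10: anodic oxidation in methanol (carbon anode, LiClO4, 0 °C) adds two methoxy groups para across ring B to give the quinone bisketal, 3,7,8-trimethoxy-2-(3,3,4,6,6-pentamethoxycyclohexa-1,4-dien-1-yl)-4H-chromen-4-one F2. Mild hydrolysis with aqueous acetic acid returns to the route at 11.

**Step 4.** Acid-promoted loss of water across C2–C3 may compete, which would remove O3. Iodination of the electron-rich ring B and ring contraction of the α-ketol are further risks. Fallback, setting out from 8: the C3 carbinol is oxidised with Dess–Martin periodinane (NaHCO3, CH2Cl2, rt) to rac-7,8-dimethoxy-2-(2,4,5-trimethoxyphenyl)chromane-3,4-dione F3. F3 enolises through C2–H on contact with a trace of Et3N and returns to the route at 9. This replaces dehydrogenation by alcohol oxidation and uses no halogen or acid.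

**Step 2.** Insertion into the electron-rich C–Br bond may be slow, and at the temperature then needed homocoupling to the biaryl may take over. Fallback, setting out from 5: bromine–lithium exchange with n-BuLi (THF, −78 °C) gives 2,4,5-trimethoxyphenyllithium F4. Transmetalation with MgBr2·OEt2 returns to the route at 6.

## Further compounds

F1 | step 3 | rac-[7,8-dimethoxy-2-(2,4,5-trimethoxyphenyl)-2H-chromen-4-yl]oxy(trimethyl)silane (one enantiomer drawn) | COc1ccc2c(c1OC)O[C@H](c1cc(OC)c(OC)cc1OC)C=C2O[Si](C)(C)C
F2 | step 6 | 3,7,8-trimethoxy-2-(3,3,4,6,6-pentamethoxycyclohexa-1,4-dien-1-yl)-4H-chromen-4-one | COC1=CC(OC)(OC)C(=CC1(OC)OC)c1oc2c(OC)c(OC)ccc2c(=O)c1OC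
F3 | step 4 | rac-7,8-dimethoxy-2-(2,4,5-trimethoxyphenyl)chromane-3,4-dione (one enantiomer drawn) | COc1ccc2c(c1OC)O[C@H](c1cc(OC)c(OC)cc1OC)C(=O)C2=O
F4 | step 2 | 2,4,5-trimethoxyphenyllithium | [Li]c1cc(OC)c(OC)cc1OC
A1 | alternative 1 | 3,7,8-trimethoxy-2-(2,4,5-trimethoxyphenyl)-4H-chromen-4-one (identical with 10) | COc1cc(OC)c(-c2oc3c(OC)c(OC)ccc3c(=O)c2OC)cc1OC
A2 | alternative 1 | (E)-3-(2,3-dimethoxyphenoxy)-2-methoxy-3-(2,4,5-trimethoxyphenyl)prop-2-enoic acid | OC(=O)/C(OC)=C(\Oc1cccc(OC)c1OC)c1cc(OC)c(OC)cc1OC
A3 | alternative 2 | 2-[2-(tert-butyldimethylsilyloxy)-5-hydroxy-4-methoxyphenyl]-3,7,8-trimethoxy-4H-chromen-4-one | COc1cc(O[Si](C)(C)C(C)(C)C)c(-c2oc3c(OC)c(OC)ccc3c(=O)c2OC)cc1O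
A4 | alternative 2 | 2-ethynyl-3,7,8-trimethoxy-4H-chromen-4-one | C#Cc1oc2c(OC)c(OC)ccc2c(=O)c1OC
A5 | alternative 2 | tert-butyl[(4-methoxyfuran-2-yl)oxy]dimethylsilane | COc1coc(O[Si](C)(C)C(C)(C)C)c1
A6 | alternative 3 | 3-hydroxy-7,8-dimethoxy-2-(2,4,5-trimethoxyphenyl)-4H-chromen-4-one (identical with 9) | COc1cc(OC)c(-c2oc3c(OC)c(OC)ccc3c(=O)c2O)cc1OC
A7 | alternative 3 | 2-bromo-2-[bromo(2,4,5-trimethoxyphenyl)methyl]-6,7-dimethoxy-1-benzofuran-3(2H)-one (relative configuration left open; both centres are lost) | COc1ccc2c(c1OC)OC(Br)(C(Br)c1cc(OC)c(OC)cc1OC)C2=O
A8 | alternative 3 | (Z)-6,7-dimethoxy-2-(2,4,5-trimethoxybenzylidene)-1-benzofuran-3(2H)-one | COc1ccc2c(c1OC)O/C(=C\c1cc(OC)c(OC)cc1OC)C2=O
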